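## Structural features

The target is a furanoheliangolide. Its ten-membered carbocycle (C1–C10) is bridged by an oxygen between C3 and C10, so that the C1 ketone, C2=C3, the bridging oxygen and quaternary C10 form a 3(2H)-furanone. A trans-fused α-methylene-γ-butyrolactone (O6–C12(=O)–C11=C13) sits on the C6–C7 edge. The Z-trisubstituted C4=C5 olefin (C15 methyl) joins the furanone to the lactone carbinol C6 and gives a cross-conjugated dienone held in a strained bridged bicycle. Three stereocentres are contiguous (C6 S, C7 S, C8 R; all-syn along the C5–C9 chain with C11 as the branch on C7), and the oxygenated quaternary C10 (R) is separated from them by the C9 methylene. C8 carries the ester of (2E)-2-(acetoxymethyl)but-2-enoic acid, itself an acrylate with an allylic acetate. The fragile sites are the methylene lactone (Michael acceptor), the side chain (base- and SN2′-sensitive), the allylic C6–O bond and the vinylogous-ester furanone, so no strong base or nucleophile can be used once lactone or side chain is present. The real difficulties are closing a ten-membered ring that holds a Z olefin and a bridge, and telling O6 from O8, since either can close a five-membered lactone on C12. The key step exploits C1: it lies between quaternary C10 (its aldehyde cannot enolise) and the C2–C5 Z-enyne, whose terminal carbon C2 is the nucleophile, and O10 is placed to add to C3 of the resulting ynone once the carbocycle exists.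

## Logic of the disconnections

37 ⇒ 29 + 35. The C8–O acyl bond is cut last because the side chain tolerates neither base, fluoride nor hydride. This removes the most labile group from every earlier intermediate. The forward step must acylate a hindered secondary hydroxyl without adding a nucleophile to the methylene lactone.

35 ⇒ 34 ⇒ 32 ⇒ 30 + 31. The Cα–C(carbinol) bond is cut (Morita–Baylis–Hillman) and the acetate is moved back by a 1,3-transposition. The tert-butyl ester is chosen because acid frees the carboxyl without cleaving the acetate. The transposition must give the E olefin, which is the thermodynamic isomer.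

29 ⇒ 28 ⇒ 25 ⇒ 24. The O6–C12 lactone bond is cut and C12 is taken down to the alcohol level, so that no ester is present when an amide base is used. The forward step requires O6 and O12 to be freed together while O8 stays masked, because O8 could lactonise on C12 equally well. This is arranged with a secondary TES ether at C6, a primary TBS ether at C12 and a hindered secondary TBS ether at C8.

24 ⇒ 23 ⇒ 22. The O10–C3 bond of the furanone is cut, turning the bridged dienone into a monocyclic ynone. O10 must be released while O6 is still blocked, because O6 sits on the Z-enyne and could attack C3 in a 5-exo mode. O10 is therefore carried as a PMB ether, removable by DDQ without touching silyl ethers. A MOM ether at C10 could not be cleaved without loss of the C6 TES ether, so it is replaced, and C12 becomes a silyl ether so that DDQ finds only one benzyl ether.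

22 ⇒ 21 ⇒ 19. The C1–C2 bond is cut and the ten-membered ring opened (key step). The result is an acyclic Z-enyne aldehyde with all four stereocentres in place. The forward step needs only chemoselectivity and a preference for ring closure. The configurations of 19 and 21 were checked centre by centre against 37 (C6 S, C7 S, C8 R, C10 R) and need no correction.

19 ⇒ 18 ⇒ 17 ⇒ 16 ⇒ 15 ⇒ 14. These are functional-group changes only. The C1/C10 diol is carried as one 4-methoxybenzylidene acetal; its reductive opening in 17 ⇒ 18 places PMB on the tertiary O10 and frees C1–OH in a single operation. The C8 and C12 oxygens of 16 come from reduction of an 8,12-lactone in 15, which in turn requires O6 to be silylated first (14 ⇒ 15).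

14 ⇒ 10 + 12. The C6–C7 bond is cut. The allyl partner is the butenolide bromide 10 and not an open-chain 2-substituted allyl bromide. In 10 the C7–C8 bond is locked trans to the CH2Br arm and C8 is a ring stereocentre, so both the chair transition state (C6 against C7) and the facial choice (C7 against C8) are predictable. An acyclic reagent would offer neither a fixed olefin geometry nor reliable 1,2-induction. 12 ⇒ 11 by oxidation.

10 ⇒ 9 ⇒ 7 + 8. The C7=C11 double bond (ring-closing metathesis) and the O8–C12 ester bond are cut. This brings in C11–C13 from a commercial acid. The forward step has to close a butenolide onto a 1,1-disubstituted acrylate.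

7 ⇒ 5 + 6. The C7–C8 bond is cut. A catalyst-controlled alkenylzinc addition sets C8; the hexenyl group supplies C7 and its tail leaves as hex-1-ene in the metathesis. The demand is facial control at an α-unbranched aldehyde.

5 ⇒ 4 ⇒ 3 ⇒ 2 ⇒ 1. C10 with its methyl, oxygen, C1 and C9 is taken from the chiral pool; 1 has the R configuration that maps onto C10 without inversion. The two carboxyls are told apart by hydroxyl-directed reduction of the one next to the carbinol.

## Other disconnections considered

Alternative 1: The cut is the C4=C5 double bond, traced back to the C4–S and C5–S bonds of the eleven-membered sulfone A1. In the forward key step A1 is chlorinated at C4 with C2Cl6 and KOt-Bu (C4 is the most acidic α-sulfonyl position, being vinylogous to the C1 ketone). 1,3-Elimination gives the episulfone, SO2 is lost, and the ring contracts to A2.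
- In favour: the large ring is made by thioether alkylation, a forgiving reaction. The extrusion is irreversible. The olefin geometry is imposed by the ring (a cis-cycloalkene is expected at this ring size, which is what is needed), so it does not have to be carried through an isomerisable enal as in the chosen plan. On this point the alternative is the equal or the better.
- Against: the base meets a lactone. The α-sulfonyl carbanion at C5 is β to the lactone oxygen on C6 and can expel it (E1cB). The furanone is also exposed to alkoxide. A2 lacks C13, so an enolate methylenation must follow on the complete tricycle.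
- Comparison: structurally this plan must assemble furanone, lactone and all stereocentres before the ring-forming event, whereas the chosen plan closes the ring on an acyclic chain and uses base only while no ester exists. Mechanistically it relies on carbanion chemistry next to leaving groups. In steps, three operations (sulfide closure, oxidation, contraction) plus methylenation replace ring closure and oxidation.

Alternative 2: The cut is the O–C3 bond of the furanone together with the C10–CH3 bond. In the forward key step AuCl3 or PtCl2 activates the C2≡C3 alkyne of the tertiary propargylic hydroxy ketone A3, the C10 ketone oxygen attacks C3, and the methyl group migrates from C1 to the oxocarbenium carbon C10 to give furanone A4.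
- In favour: the step is catalytic and atom-economical. It builds the heterocycle and the quaternary C10 at once and tolerates silyl and benzyl ethers. As a way of making a furanone ring it is the equal of step 18.
- Against: A4 is an acyclic furanone with only 11 of the 15 skeletal carbons, so the carbocycle, C6–C8 and the lactone are all still to be made. The C10 configuration depends on complete chirality transfer in a methyl shift, and methyl is a reluctant migrating group. A3 must be a single enantiomer at a tertiary carbinol flanked by a ketone, which is not a chiral-pool pattern, whereas the chosen plan takes C10 from 1.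
- Comparison: structurally the ten-membered ring would later have to be closed onto a rigid furanone, forming the bridged bicycle directly; the chosen plan closes a less strained cyclodecenyne first. In step economy it is behind, because its key step solves the smallest part of the problem.

Alternative 3: The cut is the C5–C6 bond. In the forward key step CrCl2 with catalytic NiCl2 converts the Z-alkenyl iodide of the seco aldehyde A5 into an alkenylchromium species. This adds to the C6 aldehyde, and the C6 alkoxide closes onto the C12 methyl ester to give A6, which is identical with 28.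
- In favour: the conditions are very chemoselective (furanone, acrylate ester and silyl ether survive). Ring and lactone form in one operation at the correct oxidation level, so desilylation and oxidative lactonisation (steps 19 and 20) are not needed. On endgame step economy and functional-group tolerance this alternative is the better.
- Against: C6 becomes a new stereocentre during the macrocyclisation, controlled only by the folding of the chain, whereas in the chosen plan C6 is set earlier in a chair transition state. In A5 the C7 hydrogen is α to the aldehyde and allylic to the acrylate, so epimerisation and olefin migration threaten the precursor. The ring must close with the rigid furanone and Z olefin already present, which means the strained bridged system is formed in the ring-closing step itself.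
- Comparison: mechanistically both plans add a carbon nucleophile to an aldehyde. The chosen one creates no lasting stereocentre in that step and uses a non-enolisable aldehyde. The alternative is shorter after ring closure but carries more stereochemical and stability risk at the decisive step.

Key step: step 15

Remark: atoms are numbered as in the germacranolide skeleton (C1–C15). The benzylidene acetal carbon (4 to 17) and the C1 carbinol of 21 are carried as epimer mixtures, because step 13 and step 16 respectively remove these centres.

## Route

Step 1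
Reactants: 1 (R)-citramalic acid
Product: 2 dimethyl (2R)-2-hydroxy-2-methylbutanedioate
Conditions: MeOH, H2SO4 (cat.), 50 °C
Reagents that add atoms: methanol, CO
Why: Fischer esterification of both carboxyl groups; the tertiary carbinol C10 is not involved and keeps its configuration.

Step 2
Reactants: 2 dimethyl (2R)-2-hydroxy-2-methylbutanedioate
Product: 3 methyl (3R)-3,4-dihydroxy-3-methylbutanoate
Conditions: BH3·SMe2 (1.05 equiv), NaBH4 (5 mol %), THF, 0 °C to rt; MeOH
Reagents that add atoms: none
Why: Hydroxyl-directed borane reduction: the tertiary hydroxyl forms an alkoxyborane and hydride is delivered through a five-membered chelate to the adjacent ester only (future C1), so the remote ester (future C8) survives.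

Step 3
Reactants: 3 methyl (3R)-3,4-dihydroxy-3-methylbutanoate
Product: 4 methyl 2-[(4R)-2-(4-methoxyphenyl)-4-methyl-1,3-dioxolan-4-yl]acetate
Conditions: 4-MeOC6H4CH(OMe)2, PPTS (cat.), CH2Cl2, rt
Reagents that add atoms: 4-methoxybenzaldehyde dimethyl acetal, COc1ccc(C(OC)OC)cc1
Why: Acid-catalysed transacetalisation of the 1,2-diol; the five-membered acetal should form faster than lactonisation of the primary hydroxyl onto the ester, and the new acetal centre is of no consequence.

Step 4
Reactants: 4 methyl 2-[(4R)-2-(4-methoxyphenyl)-4-methyl-1,3-dioxolan-4-yl]acetate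
Product: 5 2-[(4R)-2-(4-methoxyphenyl)-4-methyl-1,3-dioxolan-4-yl]acetaldehyde
Conditions: i-Bu2AlH (1.1 equiv), CH2Cl2, −78 °C; aq. potassium sodium tartrate
Reagents that add atoms: none
Why: Partial reduction of the ester; the tetrahedral aluminate is stable at −78 °C and collapses to the aldehyde only on work-up, and the acetal is inert at this temperature.

Step 5
Reactants: 5 2-[(4R)-2-(4-methoxyphenyl)-4-methyl-1,3-dioxolan-4-yl]acetaldehyde; 6 hex-1-yne
Product: 7 (2R,3E)-1-[(4R)-2-(4-methoxyphenyl)-4-methyl-1,3-dioxolan-4-yl]oct-3-en-2-ol
Conditions: 6, (c-C6H11)2BH, toluene, 0 °C to rt; Me2Zn, −78 °C; (−)-MIB (5 mol %), then 5, −10 °C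
Reagents that add atoms: none
Why: Catalytic asymmetric alkenylzinc addition: hydroboration gives the E-alkenylborane, boron-to-zinc exchange the alkenylzinc, and the amino-alcohol-bound zinc delivers it to the Si face of the aldehyde, which sets C8 as R under catalyst control (the remote C10 centre has little influence). The butyl tail is a placeholder that leaves in step 7.

Step 6
Reactants: 7 (2R,3E)-1-[(4R)-2-(4-methoxyphenyl)-4-methyl-1,3-dioxolan-4-yl]oct-3-en-2-ol; 8 2-(bromomethyl)prop-2-enoic acid
Product: 9 (2R,3E)-1-[(4R)-2-(4-methoxyphenyl)-4-methyl-1,3-dioxolan-4-yl]oct-3-en-2-yl 2-(bromomethyl)prop-2-enoate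
Conditions: 8, DCC, DMAP (10 mol %), CH2Cl2, 0 °C
Reagents that add atoms: none
Why: Carbodiimide (Steglich) esterification of the secondary allylic alcohol, run cold with little DMAP so that the allylic bromide is not displaced; the C8–O bond is not broken, so the configuration is retained.

Step 7
Reactants: 9 (2R,3E)-1-[(4R)-2-(4-methoxyphenyl)-4-methyl-1,3-dioxolan-4-yl]oct-3-en-2-yl 2-(bromomethyl)prop-2-enoate
Product: 10 (5R)-3-(bromomethyl)-5-{[(4R)-2-(4-methoxyphenyl)-4-methyl-1,3-dioxolan-4-yl]methyl}furan-2(5H)-one
Conditions: second-generation Grubbs catalyst RuCl2(=CHPh)(H2IMes)(PCy3) (5 mol %), toluene, 80 °C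
Reagents that add atoms: none
Why: Ring-closing metathesis between the hexenyl olefin and the 1,1-disubstituted acrylate closes the butenolide (C7=C11) and expels volatile hex-1-ene; allylic bromide and acetal tolerate the ruthenium carbene.

Step 8
Reactants: 11 (Z)-3-methylpent-2-en-4-yn-1-ol
Product: 12 (Z)-3-methylpent-2-en-4-ynal
Conditions: MnO2, CH2Cl2, 0 °C to rt; filtered solution used directly
Reagents that add atoms: none
Why: Chemoselective oxidation of the primary allylic alcohol without base or acid, so the Z geometry should be kept; the volatile aldehyde is not concentrated.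

Step 9
Reactants: 10 (5R)-3-(bromomethyl)-5-{[(4R)-2-(4-methoxyphenyl)-4-methyl-1,3-dioxolan-4-yl]methyl}furan-2(5H)-one; 12 (Z)-3-methylpent-2-en-4-ynal
Product: 14 (4R,5R)-4-[(1S,2Z)-1-hydroxy-3-methylpent-2-en-4-yn-1-yl]-5-{[(4R)-2-(4-methoxyphenyl)-4-methyl-1,3-dioxolan-4-yl]methyl}-3-methylideneoxolan-2-one, via allylindium dibromide 13 (not isolated)
Conditions: In powder, THF/H2O (1:1), rt
Reagents that add atoms: none
Why: Barbier allylation: indium inserts into the allylic C–Br bond and the allylindium adds through its γ-carbon C7 to the aldehyde carbonyl (1,2-addition with allylic transposition) in a chair Zimmerman–Traxler arrangement. The ring holds C8 trans to the CH2–In arm, so the aldehyde residue and C8 are both equatorial and O6 ends anti to C8 (C6 S), while the aldehyde approaches the ring face opposite the C9 side chain, which fixes C7 relative to C8. Aqueous indium tolerates the terminal alkyne and the acetal.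

Step 10
Reactants: 14 (4R,5R)-4-[(1S,2Z)-1-hydroxy-3-methylpent-2-en-4-yn-1-yl]-5-{[(4R)-2-(4-methoxyphenyl)-4-methyl-1,3-dioxolan-4-yl]methyl}-3-methylideneoxolan-2-one
Product: 15 (4S,5R)-4-[(1S,2Z)-3-methyl-1-(triethylsilyloxy)pent-2-en-4-yn-1-yl]-5-{[(4R)-2-(4-methoxyphenyl)-4-methyl-1,3-dioxolan-4-yl]methyl}-3-methylideneoxolan-2-one
Conditions: TESOTf, 2,6-lutidine, CH2Cl2, −78 °C
Reagents that add atoms: triethylsilyl trifluoromethanesulfonate, CC[Si](CC)(CC)OS(=O)(=O)C(F)(F)F
Why: Fast silylation of the only free hydroxyl with a non-nucleophilic base, before the lactone can migrate from O8 to O6; it makes O6 the most labile silyl ether, and the acetal should survive the silyl triflate at this temperature.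

Step 11
Reactants: 15 (4S,5R)-4-[(1S,2Z)-3-methyl-1-(triethylsilyloxy)pent-2-en-4-yn-1-yl]-5-{[(4R)-2-(4-methoxyphenyl)-4-methyl-1,3-dioxolan-4-yl]methyl}-3-methylideneoxolan-2-one
Product: 16 seco diol (6S,7S,8R,10R): C2 terminal alkyne; C6 triethylsilyl ether; free C8 and C12 hydroxyls; C1/C10 4-methoxybenzylidene acetal
Conditions: i-Bu2AlH (4 equiv), THF, −78 to 0 °C; aq. potassium sodium tartrate
Reagents that add atoms: none
Why: 1,2-Reduction of the α-methylene lactone to the allylic diol; in THF the aluminium hydride is too weakly Lewis acidic to open the benzylidene acetal, and the secondary TES ether is stable.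

Step 12
Reactants: 16 seco diol (C8-OH and C12-OH)
Product: 17 seco bis-silyl ether (6S,7S,8R,10R): C6 triethylsilyl ether; C8 and C12 tert-butyldimethylsilyl ethers; C1/C10 4-methoxybenzylidene acetal
Conditions: TBSOTf (2.5 equiv), 2,6-lutidine, CH2Cl2, −78 to −30 °C
Reagents that add atoms: tert-butyldimethylsilyl trifluoromethanesulfonate, CC(C)(C)[Si](C)(C)OS(=O)(=O)C(F)(F)F
Why: One-pot silylation of the primary allylic and the hindered secondary hydroxyl with a silyl triflate; at low temperature the acetal and the TES ether should be untouched.

Step 13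
Reactants: 17 seco bis-silyl ether with C1/C10 acetal
Product: 18 seco primary alcohol (6S,7S,8R,10R): free C1 hydroxyl; C10 4-methoxybenzyl ether; C6 triethylsilyl ether; C8 and C12 tert-butyldimethylsilyl ethers
Conditions: i-Bu2AlH (3 equiv), CH2Cl2, −20 to 0 °C; aq. potassium sodium tartrate
Reagents that add atoms: none
Why: Reductive opening of the benzylidene acetal: aluminium binds the less hindered primary oxygen, that C–O bond ionises and hydride quenches the oxocarbenium ion, leaving PMB on the tertiary O10 and freeing C1–OH; the acetal stereocentre disappears.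

Step 14
Reactants: 18 seco primary alcohol
Product: 19 seco Z-enyne aldehyde (6S,7S,8R,10R): C1 aldehyde; C10 4-methoxybenzyl ether; C6 triethylsilyl ether; C8 and C12 tert-butyldimethylsilyl ethers
Conditions: Dess–Martin periodinane, CH2Cl2, 0 °C to rt
Reagents that add atoms: none
Why: Dess–Martin oxidation under neutral conditions gives the non-enolisable α-alkoxy aldehyde; alkyne, silyl ethers and PMB ether are inert.

Step 15
Reactants: 19 seco Z-enyne aldehyde
Product: 21 ten-membered Z-enynol (6S,7S,8R,10R; C1 carbinol as either epimer), via lithium acetylide 20 (not isolated)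
Conditions: LiN(SiMe3)2 (1.5 equiv), THF (0.003 M), −30 to 0 °C; AcOH
Reagents that add atoms: none
Why: LiN(SiMe3)2 removes the acetylenic proton at C2 to give acetylide 20, which adds to the C1 aldehyde and forms the C1–C2 bond. The closest known reaction type is the base-mediated intramolecular acetylide–aldehyde condensation used to close ten-membered rings that contain a Z-enyne. The ring closes in the 10-exo-trig mode, with the carbonyl oxygen ending outside the ring. The only new stereocentre, C1, is not controlled and need not be, because step 16 oxidises it. The step needs chemoselectivity and ring closure in preference to oligomerisation: C10 is quaternary, so the aldehyde has no α-hydrogen; no ester or lactone is present (C12 is a silyl ether); and the PMB and silyl ethers are inert to the amide base. Addition of the amide to the hindered aldehyde is reversible at low temperature, whereas acetylide addition is not. High dilution and the Z olefin, which turns C2 back towards C1, favour the intramolecular path, and the cyclodecenyne formed is less strained than the bridged dienone made from it in step 18.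

Step 16
Reactants: 21 ten-membered Z-enynol
Product: 22 ten-membered Z-enynone (6S,7S,8R,10R): C1 ketone; C10 4-methoxybenzyl ether
Conditions: Dess–Martin periodinane, CH2Cl2, 0 °C
Reagents that add atoms: none
Why: Dess–Martin oxidation of the propargylic carbinol removes the uncontrolled C1 centre and gives the conjugated ynone.

Step 17
Reactants: 22 ten-membered Z-enynone
Product: 23 hydroxy ynone (6S,7S,8R,10R): free tertiary C10 hydroxyl
Conditions: DDQ, CH2Cl2/aq. NaH2PO4–Na2HPO4 (pH 7), 0 °C
Reagents that add atoms: none
Why: Oxidative debenzylation: DDQ abstracts hydride from the electron-rich benzyl ether and water hydrolyses the oxocarbenium ion, freeing O10 while all three silyl ethers stay; O6 therefore remains blocked while the alkyne is still present.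

Step 18
Reactants: 23 hydroxy ynone
Product: 24 bridged 3(2H)-furanone (6S,7S,8R,10R): C6 triethylsilyl ether; C8 and C12 tert-butyldimethylsilyl ethers
Conditions: AuCl3 (5 mol %), CH2Cl2, rt
Reagents that add atoms: none
Why: The gold salt activates the ynone π-bond, O10 attacks C3 transannularly in the 5-endo-dig mode and protodeauration gives the furanone; this is the known gold-catalysed cyclisation of γ-hydroxy ynones, and it relieves the strain of the cyclic alkyne.

Step 19
Reactants: 24 bridged 3(2H)-furanone
Product: 25 furanone diol (6S,7R,8R,10R): free C6 and C12 hydroxyls; C8 tert-butyldimethylsilyl ether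
Conditions: HF·pyridine, pyridine, THF, 0 °C
Reagents that add atoms: none
Why: Buffered fluoride cleaves the secondary TES ether and the unhindered primary allylic TBS ether much faster than the secondary TBS ether at C8, which is shielded by the C7 branch and the neopentyl-type C9.

Step 20
Reactants: 25 furanone diol
Product: 28 C8-silylated tricyclic methylene lactone (6S,7R,8R,10R), via hydroxy enal 26 (not isolated), via lactol 27 (not isolated)
Conditions: TEMPO (20 mol %), PhI(OAc)2 (3 equiv), CH2Cl2, rt
Reagents that add atoms: none
Why: Oxidative lactonisation: the oxoammonium species oxidises the primary allylic alcohol to the enal, O6 closes the lactol and a second oxidation gives the lactone. The secondary C6 carbinol is oxidised far more slowly than the primary one, and O8 is still silylated, so only the 6,12-lactone can form.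

Step 21
Reactants: 28 C8-silylated tricyclic methylene lactone
Product: 29 C8 alcohol of the tricyclic methylene lactone (6S,7S,8R,10R)
Conditions: HF·pyridine (excess), THF, rt
Reagents that add atoms: none
Why: Acidic fluoride removes the hindered TBS ether without the basic conditions that would cause conjugate addition to the methylene lactone.

Step 22
Reactants: 30 tert-butyl acrylate; 31 acetaldehyde
Product: 32 tert-butyl 3-hydroxy-2-methylidenebutanoate (racemic)
Conditions: DABCO (1 equiv), 1,4-dioxane/H2O (1:1), rt
Reagents that add atoms: none
Why: Morita–Baylis–Hillman reaction, with the aqueous medium speeding up the sluggish tert-butyl acrylate; the carbinol centre is racemic and is destroyed in step 23.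

Step 23
Reactants: 32 tert-butyl 3-hydroxy-2-methylidenebutanoate
Product: 34 tert-butyl (2E)-2-(acetoxymethyl)but-2-enoate, via secondary acetate 33 (not isolated)
Conditions: Ac2O, Et3N, DMAP (cat.), CH2Cl2, 0 °C; then DABCO (20 mol %), THF, 65 °C
Reagents that add atoms: acetic anhydride, CC(=O)OC(C)=O
Why: Acetylation followed by amine-catalysed 1,3-transposition (SN2′ addition of DABCO, return of acetate at the primary carbon) gives the thermodynamically preferred trisubstituted olefin with the methyl group trans to the ester, which is the E isomer.

Step 24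
Reactants: 34 tert-butyl (2E)-2-(acetoxymethyl)but-2-enoate
Product: 35 (2E)-2-(acetoxymethyl)but-2-enoic acid
Conditions: TFA, CH2Cl2, 0 °C to rt
Reagents that add atoms: none
Why: Acidolysis of the tert-butyl ester with loss of 2-methylpropene leaves the acetate and the olefin geometry untouched, which saponification of a simple alkyl ester would not.

Step 25
Reactants: 29 C8 alcohol of the tricyclic methylene lactone; 35 (2E)-2-(acetoxymethyl)but-2-enoic acid
Product: 37 target CNP0176571.1, via mixed anhydride 36 (not isolated)
Conditions: 35, 2,4,6-Cl3C6H2COCl, Et3N, toluene, rt; then 29, DMAP, rt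
Reagents that add atoms: none
Why: Yamaguchi esterification: the mixed anhydride acylates DMAP and the acylpyridinium ion esterifies the hindered C8 hydroxyl under nearly neutral conditions; no stereocentre is touched and the E side-chain olefin is the stable isomer.

## Compound list

1 | (R)-citramalic acid, (2R)-2-hydroxy-2-methylbutanedioic acid | C[C@@](O)(CC(=O)O)C(=O)O | starting material
2 | dimethyl (2R)-2-hydroxy-2-methylbutanedioate | COC(=O)C[C@@](C)(O)C(=O)OC | intermediate
3 | methyl (3R)-3,4-dihydroxy-3-methylbutanoate | COC(=O)C[C@@](C)(O)CO | intermediate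
4 | methyl 2-[(4R)-2-(4-methoxyphenyl)-4-methyl-1,3-dioxolan-4-yl]acetate (acetal carbon as both epimers) | COC(=O)C[C@@]1(C)OC(c2ccc(OC)cc2)OC1 | intermediate
5 | 2-[(4R)-2-(4-methoxyphenyl)-4-methyl-1,3-dioxolan-4-yl]acetaldehyde | O=CC[C@@]1(C)OC(c2ccc(OC)cc2)OC1 | intermediate
6 | hex-1-yne | CCCCC#C | starting material
7 | (2R,3E)-1-[(4R)-2-(4-methoxyphenyl)-4-methyl-1,3-dioxolan-4-yl]oct-3-en-2-ol | CCCC/C=C/[C@H](O)C[C@@]1(C)OC(c2ccc(OC)cc2)OC1 | intermediate
8 | 2-(bromomethyl)prop-2-enoic acid | C=C(CBr)C(=O)O | starting material
9 | (2R,3E)-1-[(4R)-2-(4-methoxyphenyl)-4-methyl-1,3-dioxolan-4-yl]oct-3-en-2-yl 2-(bromomethyl)prop-2-enoate | CCCC/C=C/[C@H](OC(=O)C(=C)CBr)C[C@@]1(C)OC(c2ccc(OC)cc2)OC1 | intermediate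
10 | (5R)-3-(bromomethyl)-5-{[(4R)-2-(4-methoxyphenyl)-4-methyl-1,3-dioxolan-4-yl]methyl}furan-2(5H)-one | BrCC1=C[C@@H](C[C@@]2(C)OC(c3ccc(OC)cc3)OC2)OC1=O | intermediate
11 | (Z)-3-methylpent-2-en-4-yn-1-ol | C#C/C(C)=C\CO | starting material
12 | (Z)-3-methylpent-2-en-4-ynal | C#C/C(C)=C\C=O | intermediate
13 | allylindium dibromide derived from 10 (idealised monomer, not isolated) | Br[In](Br)CC1=C[C@@H](C[C@@]2(C)OC(c3ccc(OC)cc3)OC2)OC1=O | intermediate
14 | (4R,5R)-4-[(1S,2Z)-1-hydroxy-3-methylpent-2-en-4-yn-1-yl]-5-{[(4R)-2-(4-methoxyphenyl)-4-methyl-1,3-dioxolan-4-yl]methyl}-3-methylideneoxolan-2-one | C#C/C(C)=C\[C@H](O)[C@H]1C(=C)C(=O)O[C@@H]1C[C@@]2(C)OC(c3ccc(OC)cc3)OC2 | intermediate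
15 | (4S,5R)-4-[(1S,2Z)-3-methyl-1-(triethylsilyloxy)pent-2-en-4-yn-1-yl]-5-{[(4R)-2-(4-methoxyphenyl)-4-methyl-1,3-dioxolan-4-yl]methyl}-3-methylideneoxolan-2-one | C#C/C(C)=C\[C@H](O[Si](CC)(CC)CC)[C@H]1C(=C)C(=O)O[C@@H]1C[C@@]2(C)OC(c3ccc(OC)cc3)OC2 | intermediate
16 | seco diol (6S,7S,8R,10R): C6 OTES, C8 OH, C12 OH, C1/C10 4-methoxybenzylidene acetal, C2 terminal alkyne | C#C/C(C)=C\[C@H](O[Si](CC)(CC)CC)[C@@H](C(=C)CO)[C@H](O)C[C@@]1(C)OC(c2ccc(OC)cc2)OC1 | intermediate
17 | seco bis-silyl ether (6S,7S,8R,10R): C6 OTES, C8 OTBS, C12 OTBS, C1/C10 4-methoxybenzylidene acetal | C#C/C(C)=C\[C@H](O[Si](CC)(CC)CC)[C@@H](C(=C)CO[Si](C)(C)C(C)(C)C)[C@H](O[Si](C)(C)C(C)(C)C)C[C@@]1(C)OC(c2ccc(OC)cc2)OC1 | intermediate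
18 | seco primary alcohol (6S,7S,8R,10R): C1 OH, C10 OPMB, C6 OTES, C8 OTBS, C12 OTBS | C#C/C(C)=C\[C@H](O[Si](CC)(CC)CC)[C@@H](C(=C)CO[Si](C)(C)C(C)(C)C)[C@H](O[Si](C)(C)C(C)(C)C)C[C@@](C)(OCc1ccc(OC)cc1)CO | intermediate
19 | seco Z-enyne aldehyde (6S,7S,8R,10R): C1 CHO, C10 OPMB, C6 OTES, C8 OTBS, C12 OTBS | C#C/C(C)=C\[C@H](O[Si](CC)(CC)CC)[C@@H](C(=C)CO[Si](C)(C)C(C)(C)C)[C@H](O[Si](C)(C)C(C)(C)C)C[C@@](C)(OCc1ccc(OC)cc1)C=O | intermediate
20 | lithium acetylide of 19 (not isolated) | [Li]C#C/C(C)=C\[C@H](O[Si](CC)(CC)CC)[C@@H](C(=C)CO[Si](C)(C)C(C)(C)C)[C@H](O[Si](C)(C)C(C)(C)C)C[C@@](C)(OCc1ccc(OC)cc1)C=O | intermediate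
21 | ten-membered Z-enynol (6S,7S,8R,10R; C1 carbinol either epimer): C10 OPMB, C6 OTES, C8 OTBS, C12 OTBS | OC1C#C/C(C)=C\[C@H](O[Si](CC)(CC)CC)[C@@H](C(=C)CO[Si](C)(C)C(C)(C)C)[C@H](O[Si](C)(C)C(C)(C)C)C[C@@]1(C)OCc2ccc(OC)cc2 | intermediate
22 | ten-membered Z-enynone (6S,7S,8R,10R): C1 ketone, C10 OPMB | O=C1C#C/C(C)=C\[C@H](O[Si](CC)(CC)CC)[C@@H](C(=C)CO[Si](C)(C)C(C)(C)C)[C@H](O[Si](C)(C)C(C)(C)C)C[C@@]1(C)OCc2ccc(OC)cc2 | intermediate
23 | hydroxy ynone (6S,7S,8R,10R): C1 ketone, free C10 OH | O=C1C#C/C(C)=C\[C@H](O[Si](CC)(CC)CC)[C@@H](C(=C)CO[Si](C)(C)C(C)(C)C)[C@H](O[Si](C)(C)C(C)(C)C)C[C@@]1(C)O | intermediate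
24 | bridged 3(2H)-furanone (6S,7S,8R,10R): 3,10-oxygen bridge, C6 OTES, C8 OTBS, C12 OTBS | CC[Si](CC)(CC)O[C@H]1/C=C(/C)C2=CC(=O)[C@@](C)(C[C@@H](O[Si](C)(C)C(C)(C)C)[C@@H]1C(=C)CO[Si](C)(C)C(C)(C)C)O2 | intermediate
25 | furanone diol (6S,7R,8R,10R): C6 OH, C12 OH, C8 OTBS | O[C@H]1/C=C(/C)C2=CC(=O)[C@@](C)(C[C@@H](O[Si](C)(C)C(C)(C)C)[C@@H]1C(=C)CO)O2 | intermediate
26 | hydroxy enal (6S,7R,8R,10R): C6 OH, C12 aldehyde, C8 OTBS (not isolated) | O[C@H]1/C=C(/C)C2=CC(=O)[C@@](C)(C[C@@H](O[Si](C)(C)C(C)(C)C)[C@@H]1C(=C)C=O)O2 | intermediate
27 | 6,12-lactol (6S,7R,8R,10R; lactol carbon either epimer), C8 OTBS (not isolated) | C=C1C(O)O[C@H]2/C=C(/C)C3=CC(=O)[C@@](C)(C[C@@H](O[Si](C)(C)C(C)(C)C)[C@H]12)O3 | intermediate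
28 | C8-silylated tricyclic methylene lactone (6S,7R,8R,10R) | C=C1C(=O)O[C@H]2/C=C(/C)C3=CC(=O)[C@@](C)(C[C@@H](O[Si](C)(C)C(C)(C)C)[C@H]12)O3 | intermediate
29 | C8 alcohol of the tricyclic methylene lactone (6S,7S,8R,10R) | C=C1C(=O)O[C@H]2/C=C(/C)C3=CC(=O)[C@@](C)(C[C@@H](O)[C@H]12)O3 | intermediate
30 | tert-butyl acrylate | C=CC(=O)OC(C)(C)C | starting material
31 | acetaldehyde | CC=O | starting material
32 | tert-butyl 3-hydroxy-2-methylidenebutanoate (racemic) | CC(O)C(=C)C(=O)OC(C)(C)C | intermediate
33 | tert-butyl 3-acetoxy-2-methylidenebutanoate (racemic, not isolated) | CC(OC(C)=O)C(=C)C(=O)OC(C)(C)C | intermediate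
34 | tert-butyl (2E)-2-(acetoxymethyl)but-2-enoate | C/C=C(\COC(C)=O)C(=O)OC(C)(C)C | intermediate
35 | (2E)-2-(acetoxymethyl)but-2-enoic acid | C/C=C(\COC(C)=O)C(=O)O | intermediate
36 | mixed anhydride of 35 with 2,4,6-trichlorobenzoic acid (not isolated) | C/C=C(\COC(C)=O)C(=O)OC(=O)c1c(Cl)cc(Cl)cc1Cl | intermediate
37 | CNP0176571.1, (6S,7S,8R,10R)-8-O-[(2E)-2-(acetoxymethyl)but-2-enoyl]-1-oxo-3,10-epoxygermacra-2,4Z,11(13)-trien-6,12-olide | C=C1C(=O)O[C@H]2/C=C(/C)C3=CC(=O)[C@@](C)(C[C@@H](OC(=O)/C(=C/C)COC(C)=O)[C@H]12)O3 | target

## Step count and least certain steps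

Total step count: 25. Longest linear sequence: 21 steps (steps 1–7, 9–21 and 25). Steps 8 and 22–24 are side branches.

**Step 15 (key step).** The most likely failure is oligomerisation through intermolecular acetylide addition, together with consumption of the hindered aldehyde by the amide base if alkyne deprotonation is slow. Fallback, setting out from 18 and returning at 21: the terminal alkyne is iodinated (N-iodosuccinimide, AgNO3 cat., acetone) to the iodoalkyne alcohol F1. Dess–Martin oxidation gives the iodoalkyne aldehyde F2. CrCl2 with catalytic NiCl2 in THF at high dilution then closes the ring by a base-free Nozaki–Hiyama–Kishi alkynylation to give 21.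

**Step 9.** The most likely failure is loss of the Z geometry of the enynal before it is captured, and metal-promoted cycloisomerisation of the Z-enynol product or acyl migration from O8 to O6, all of which would lower the amount of the desired adduct. Fallback, setting out from 10 and returning at 14, with the alkyne introduced after the C6–C7 bond: but-2-yn-1-ol is converted with NaAlH2(OCH2CH2OCH3)2 and then I2 into (Z)-3-iodobut-2-en-1-ol F3. MnO2 gives (Z)-3-iodobut-2-enal F4. The same indium Barbier reaction with 10 gives the iodo adduct F5. Sonogashira coupling with ethynyltrimethylsilane (Pd(PPh3)2Cl2, CuI, Et3N) gives the C-silylated enyne F6. Bu4NF buffered with AcOH removes the C-silyl group to give 14.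

**Step 5.** The most likely failure is insufficient facial selectivity in the addition to an α-unbranched aldehyde, which would give a mixture of C8 epimers. Fallback, setting out from 7 (as the epimer mixture) and returning at 7: MnO2 oxidises the allylic alcohol to the enone F7. Corey–Bakshi–Shibata reduction with the (S)-methyl oxazaborolidine and catecholborane at −78 °C, the alkenyl group acting as the large substituent, sets C8 as R by asymmetric reduction in place of asymmetric addition.

**Step 18.** The most likely failure is acid-promoted loss of the C6 TES group by traces of HCl from the gold salt, after which O6 could compete for C3, or a slow transannular addition. Fallback, setting out from 23 and returning at 24: diethylamine in ethanol adds to the ynone to give the enaminone F8. Dilute acetic acid then lets O10 displace the amine by addition–elimination at C3, which gives furanone 24 without a metal catalyst.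

## Further compounds

F1 | step 15 | iodoalkyne alcohol: 18 with iodine on C2 | IC#C/C(C)=C\[C@H](O[Si](CC)(CC)CC)[C@@H](C(=C)CO[Si](C)(C)C(C)(C)C)[C@H](O[Si](C)(C)C(C)(C)C)C[C@@](C)(OCc1ccc(OC)cc1)CO
F2 | step 15 | iodoalkyne aldehyde: 19 with iodine on C2 | IC#C/C(C)=C\[C@H](O[Si](CC)(CC)CC)[C@@H](C(=C)CO[Si](C)(C)C(C)(C)C)[C@H](O[Si](C)(C)C(C)(C)C)C[C@@](C)(OCc1ccc(OC)cc1)C=O
F3 | step 9 | (Z)-3-iodobut-2-en-1-ol | C/C(I)=C/CO
F4 | step 9 | (Z)-3-iodobut-2-enal | C/C(I)=C/C=O
F5 | step 9 | iodo adduct: analogue of 14 with iodine in place of the ethynyl group, same configuration | C/C(I)=C/[C@H](O)[C@H]1C(=C)C(=O)O[C@@H]1C[C@@]2(C)OC(c3ccc(OC)cc3)OC2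
F6 | step 9 | C-trimethylsilyl derivative of 14 | C[Si](C)(C)C#C/C(C)=C\[C@H](O)[C@H]1C(=C)C(=O)O[C@@H]1C[C@@]2(C)OC(c3ccc(OC)cc3)OC2
F7 | step 5 | (3E)-1-[(4R)-2-(4-methoxyphenyl)-4-methyl-1,3-dioxolan-4-yl]oct-3-en-2-one | CCCC/C=C/C(=O)C[C@@]1(C)OC(c2ccc(OC)cc2)OC1
F8 | step 18 | enaminone: diethylamine adduct of 23 at C3 (C2=C3 geometry not defined) | O=C1C=C(N(CC)CC)/C(C)=C\[C@H](O[Si](CC)(CC)CC)[C@@H](C(=C)CO[Si](C)(C)C(C)(C)C)[C@H](O[Si](C)(C)C(C)(C)C)C[C@@]1(C)O
A1 | alternative 1 | eleven-membered sulfone bridging C4 and C5, C8 OTBS, saturated lactone (C4 either epimer) | C1C(=O)O[C@H]2CS(=O)(=O)C(C)C3=CC(=O)[C@@](C)(C[C@@H](O[Si](C)(C)C(C)(C)C)[C@H]12)O3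
A2 | alternative 1 | C8-silylated tricyclic core without the exocyclic methylene | C1C(=O)O[C@H]2/C=C(/C)C3=CC(=O)[C@@](C)(C[C@@H](O[Si](C)(C)C(C)(C)C)[C@H]12)O3
A3 | alternative 2 | (R)-tertiary propargylic hydroxy ketone with Z-enyne, C6 OTBS and C8 OPMB | CC(C)(C)[Si](C)(C)OC/C=C(/C)C#C[C@@](C)(O)C(=O)CCOCc1ccc(OC)cc1
A4 | alternative 2 | acyclic 3(2H)-furanone with quaternary C10, Z C4–C5 olefin, C6 OTBS and C8 OPMB | CC(C)(C)[Si](C)(C)OC/C=C(/C)C1=CC(=O)[C@@](C)(CCOCc2ccc(OC)cc2)O1
A5 | alternative 3 | seco Z-alkenyl iodide aldehyde with furanone, C8 OTBS and C12 methyl ester | I/C=C(/C)C1=CC(=O)[C@@](C)(C[C@@H](O[Si](C)(C)C(C)(C)C)[C@@H](C=O)C(=C)C(=O)OC)O1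
A6 | alternative 3 | C8-silylated tricyclic methylene lactone (identical with 28) | C=C1C(=O)O[C@H]2/C=C(/C)C3=CC(=O)[C@@](C)(C[C@@H](O[Si](C)(C)C(C)(C)C)[C@H]12)O3
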